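The quinone ring of the 2‑methyl‑1,4‑naphthoquinone (C1, C2, C3, C4, C4a, C8a) is cut across its two para‑related bonds, C4–C4a and C1–C2. The key step rebuilds both in one flask from a benzaldehyde (C8a–C1; iodine on C4a, bromine on C7) and a (Z)‑3‑iodocrotonate (C2–C3–C4): the alkenylmagnesium adds to the aldehyde, then iodine–lithium exchange closes the ring by acyl substitution. It exploits the cis C2=C3 alkene and the 1,4‑dioxygenation: aldehyde plus ester give the hydroquinone level, trapped as the dimethyl ether. The geraniol‑derived side chain (Sharpless epoxidation, Payne rearrangement trapped by a propargyl anion) is joined by B‑alkyl Suzuki coupling before the quinone is unveiled.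

Key step: step 2

Assumption: the acetoxy‑bearing carbon is R and the tertiary carbinol carbon is S (read from the SMILES), the anti pattern that results from an E‑epoxide after inversion at one carbon; compounds 1, 3 and 9 are taken as commercial.

Step 1
Reactants: 1 ethyl but‑2‑ynoate
Product: 2 ethyl (2Z)‑3‑iodobut‑2‑enoate
Conditions: NaI, AcOH, 115 °C
Reagents that add atoms: sodium iodide, [Na+].[I-]
Why: Conjugate hydroiodination of the ynoate, in which iodide adds at C3 and acetic acid protonates C2 from the opposite face, should give the Z isomer with iodine cis to the ester.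

Step 2
Reactants: 2 ethyl (2Z)‑3‑iodobut‑2‑enoate; 3 5‑bromo‑2‑iodobenzaldehyde
Product: 8 7‑bromo‑1,4‑dimethoxy‑2‑methylnaphthalene, via alkenylmagnesium chloride 4 (not isolated), via hydroxy ester magnesium alkoxide 5 (not isolated), via ring‑closed keto alkoxide 6 (not isolated), via hydroquinone dianion 7 (not isolated)
Conditions: 2, i‑PrMgCl (1.05 equiv), THF, −78 °C; then 3, −78 °C; then n‑BuLi (1.05 equiv), −78 °C → rt; then DMPU, Me2SO4 (4 equiv), 0 °C → rt
Reagents that add atoms: dimethyl sulfate, COS(=O)(=O)OC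
Why: Iodine–magnesium exchange on the activated alkenyl iodide gives the ester‑chelated (Z)‑alkenylmagnesium 4 with retention, which adds to the aldehyde of 3 (Grignard 1,2‑addition, forming C1–C2); at −78 °C the magnesium alkoxide 5 should stay open‑chain, n‑BuLi then exchanges the aryl iodide much faster than it touches the bromide or the ester, and the aryllithium attacks the cis‑held ester in a Parham cyclization (forming C4–C4a) to give 6. The closest known reaction types are the addition of (Z)‑3‑magnesiated enoates to aldehydes and Parham cyclizations onto esters, and the sequence parallels the one‑flask anthraquinone synthesis by double metalation of a benzylic alkoxide. The single ring that closes is the six‑membered carbocycle C1–C2–C3–C4–C4a–C8a, by 6‑exo‑trig addition–elimination at the ester carbonyl. The carbinol centre at C1 of 5 is formed without control and is erased when ethoxide‑mediated enolization aromatizes 6 to the dianion of 7, which Me2SO4 O‑methylates (Williamson) to 8. The regiochemistry is fixed by the substrate: iodine para to bromine puts C4 on C4a, the aldehyde carbon meta to bromine becomes C1 next to the methyl‑bearing C2, and the Z geometry of 2 keeps the ester within reach.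

Step 3
Reactants: 9 geraniol
Product: 10 (2S,3S)‑2,3‑epoxygeraniol
Conditions: Ti(OiPr)4 (5 mol %), L‑(+)‑diethyl tartrate (7.5 mol %), t‑BuOOH, 4 Å molecular sieves, CH2Cl2, −20 °C
Reagents that add atoms: tert‑butyl hydroperoxide, CC(C)(C)OO
Why: Sharpless asymmetric epoxidation is directed by the allylic hydroxyl to the 2,3‑alkene only, and the catalyst formed from Ti(OiPr)4 and L‑(+)‑diethyl tartrate should deliver oxygen to the face that sets both epoxide carbons as S.

Step 4
Reactants: 10 (2S,3S)‑2,3‑epoxygeraniol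
Product: 13 (5R,6S)‑6,10‑dimethylundec‑9‑en‑1‑yne‑5,6‑diol, via terminal epoxy alkoxide 11 (not isolated), via silylalkyne diol 12 (not isolated)
Conditions: n‑BuLi (1.0 equiv), LiCl (3 equiv), THF, −78 → 0 °C; then 3‑lithio‑1‑(trimethylsilyl)propyne (3 equiv, from 1‑(trimethylsilyl)propyne and n‑BuLi, THF, −78 °C), DMPU, 0 °C → rt; then MeOH, K2CO3 (0.2 equiv), rt
Reagents that add atoms: 1‑(trimethylsilyl)propyne, CC#C[Si](C)(C)C
Why: The lithium alkoxide of 10 equilibrates, promoted by LiCl, with the terminal epoxide 11 by Payne rearrangement (intramolecular SN2 at the secondary epoxide carbon with inversion, the tertiary carbon keeping its oxygen and configuration), the hindered trisubstituted epoxide of 10 is inert to the propargyllithium while 11 is opened at its CH2 terminus (Payne rearrangement with in‑flask trapping by an organometallic carbon nucleophile, the reaction type known for organocuprates in aprotic media), and methanolysis removes the alkynyl silyl group of 12, so the anti 5R,6S diol follows from the E epoxide.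

Step 5
Reactants: 13 (5R,6S)‑6,10‑dimethylundec‑9‑en‑1‑yne‑5,6‑diol
Product: 15 (3E,7R,8S)‑4,8,12‑trimethyltrideca‑1,3,11‑triene‑7,8‑diol, via alkenylalane 14 (not isolated)
Conditions: AlMe3 (5 equiv), Cp2ZrCl2 (0.5 equiv), CH2Cl2, 0 °C → rt; then vinyl bromide, Pd(PPh3)4 (5 mol %), ZnCl2 (20 mol %), THF, rt
Reagents that add atoms: trimethylaluminium, C[Al](C)C; vinyl bromide, C=CBr
Why: Negishi zirconium‑catalysed carboalumination adds methyl and aluminium syn across the terminal alkyne (methyl to the internal carbon), which fixes the E trisubstituted alkene, and palladium/zinc‑catalysed Negishi coupling of 14 with vinyl bromide proceeds with retention while the hydroxyls are carried as aluminium alkoxides.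

Step 6
Reactants: 15 (3E,7R,8S)‑4,8,12‑trimethyltrideca‑1,3,11‑triene‑7,8‑diol; 8 7‑bromo‑1,4‑dimethoxy‑2‑methylnaphthalene
Product: 17 (3E,7R,8S)‑1‑(5,8‑dimethoxy‑7‑methylnaphthalen‑2‑yl)‑4,8,12‑trimethyltrideca‑3,11‑diene‑7,8‑diol, via B‑alkyl‑9‑BBN 16 (not isolated)
Conditions: 9‑BBN (3.4 equiv), THF, 0 °C → rt; then 8, Pd(OAc)2 (5 mol %), SPhos (10 mol %), K3PO4 (3 M in H2O), THF, 60 °C
Reagents that add atoms: none
Why: 9‑BBN hydroborates only the terminal monosubstituted alkene of the diene in the anti‑Markovnikov sense (the trisubstituted alkenes are too hindered and the hydroxyls are taken up as borinates by the excess reagent), and B‑alkyl Suzuki–Miyaura coupling of 16 with the aryl bromide forms the ArCH2–CH2 bond.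

Step 7
Reactants: 17 (3E,7R,8S)‑1‑(5,8‑dimethoxy‑7‑methylnaphthalen‑2‑yl)‑4,8,12‑trimethyltrideca‑3,11‑diene‑7,8‑diol
Product: 18 (3E,7R,8S)‑1‑(5,8‑dimethoxy‑7‑methylnaphthalen‑2‑yl)‑8‑hydroxy‑4,8,12‑trimethyltrideca‑3,11‑dien‑7‑yl acetate
Conditions: Ac2O (1.5 equiv), pyridine, DMAP (5 mol %), CH2Cl2, 0 °C → rt
Reagents that add atoms: acetic anhydride, CC(=O)OC(C)=O
Why: DMAP‑catalysed acylation esterifies the secondary hydroxyl and leaves the hindered tertiary one, with retention at C7 because its C–O bond is not broken.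

Step 8
Reactants: 18 (3E,7R,8S)‑1‑(5,8‑dimethoxy‑7‑methylnaphthalen‑2‑yl)‑8‑hydroxy‑4,8,12‑trimethyltrideca‑3,11‑dien‑7‑yl acetate
Product: 19 chabrolonaphthoquinone B
Conditions: (NH4)2Ce(NO3)6 (2.5 equiv), MeCN/H2O, 0 °C
Reagents that add atoms: water, O
Why: Oxidative demethylation of the 1,4‑dimethoxynaphthalene by tetravalent cerium (two one‑electron oxidations, water adds at the methoxy‑bearing carbons and methanol leaves) is the standard unmasking of a quinone and should spare the trisubstituted alkenes, the acetate and the tertiary alcohol.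

Compound list
1 | ethyl but‑2‑ynoate | CC#CC(=O)OCC | starting material
2 | ethyl (2Z)‑3‑iodobut‑2‑enoate | C/C(I)=C/C(=O)OCC | intermediate
3 | 5‑bromo‑2‑iodobenzaldehyde | O=Cc1cc(Br)ccc1I | starting material
4 | ethyl (2Z)‑3‑(chloromagnesio)but‑2‑enoate | C/C([Mg]Cl)=C/C(=O)OCC | intermediate
5 | ethyl (2Z)‑4‑(5‑bromo‑2‑iodophenyl)‑4‑hydroxy‑3‑methylbut‑2‑enoate, racemic, present as its chloromagnesium alkoxide | CCOC(=O)/C=C(/C)C(O)c1cc(Br)ccc1I | intermediate
6 | 6‑bromo‑4‑hydroxy‑3‑methylnaphthalen‑1(4H)‑one, racemic, present as its alkoxide | O=C1C=C(C)C(O)c2cc(Br)ccc12 | intermediate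
7 | 7‑bromo‑2‑methylnaphthalene‑1,4‑diol, present as its dianion | Cc1cc(O)c2ccc(Br)cc2c1O | intermediate
8 | 7‑bromo‑1,4‑dimethoxy‑2‑methylnaphthalene | COc1cc(C)c(OC)c2cc(Br)ccc12 | intermediate
9 | geraniol, (2E)‑3,7‑dimethylocta‑2,6‑dien‑1‑ol | CC(C)=CCC/C(C)=C/CO | starting material
10 | (2S,3S)‑2,3‑epoxygeraniol, [(2S,3S)‑3‑methyl‑3‑(4‑methylpent‑3‑en‑1‑yl)oxiran‑2‑yl]methanol | OC[C@@H]1O[C@@]1(C)CCC=C(C)C | intermediate
11 | (2S)‑6‑methyl‑2‑[(2R)‑oxiran‑2‑yl]hept‑5‑en‑2‑ol, present as its lithium alkoxide | O1[C@H](C1)[C@@](C)(O)CCC=C(C)C | intermediate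
12 | (5R,6S)‑6,10‑dimethyl‑1‑(trimethylsilyl)undec‑9‑en‑1‑yne‑5,6‑diol | O[C@H](CCC#C[Si](C)(C)C)[C@@](C)(O)CCC=C(C)C | intermediate
13 | (5R,6S)‑6,10‑dimethylundec‑9‑en‑1‑yne‑5,6‑diol | O[C@H](CCC#C)[C@@](C)(O)CCC=C(C)C | intermediate
14 | (1E,5R,6S)‑alkenyl(dimethyl)alane of 13 (methyl on C2, aluminium on C1), both hydroxyls as dimethylaluminium alkoxides | C[Al](C)O[C@H](CC/C(C)=C/[Al](C)C)[C@@](C)(O[Al](C)C)CCC=C(C)C | intermediate
15 | (3E,7R,8S)‑4,8,12‑trimethyltrideca‑1,3,11‑triene‑7,8‑diol | O[C@H](CC/C(C)=C/C=C)[C@@](C)(O)CCC=C(C)C | intermediate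
16 | 9‑[(3E,7R,8S)‑7,8‑dihydroxy‑4,8,12‑trimethyltrideca‑3,11‑dien‑1‑yl]‑9‑borabicyclo[3.3.1]nonane, both hydroxyls as 9‑BBN borinates | B1(O[C@H](CC/C(C)=C/CCB2C3CCCC2CCC3)[C@@](C)(OB2C3CCCC2CCC3)CCC=C(C)C)C2CCCC1CCC2 | intermediate
17 | (3E,7R,8S)‑1‑(5,8‑dimethoxy‑7‑methylnaphthalen‑2‑yl)‑4,8,12‑trimethyltrideca‑3,11‑diene‑7,8‑diol | O[C@H](CC/C(C)=C/CCc1ccc2c(OC)cc(C)c(OC)c2c1)[C@@](C)(O)CCC=C(C)C | intermediate
18 | (3E,7R,8S)‑1‑(5,8‑dimethoxy‑7‑methylnaphthalen‑2‑yl)‑8‑hydroxy‑4,8,12‑trimethyltrideca‑3,11‑dien‑7‑yl acetate | CC(=O)O[C@H](CC/C(C)=C/CCc1ccc2c(OC)cc(C)c(OC)c2c1)[C@@](C)(O)CCC=C(C)C | intermediate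
19 | chabrolonaphthoquinone B, (3E,7R,8S)‑8‑hydroxy‑4,8,12‑trimethyl‑1‑(7‑methyl‑5,8‑dioxo‑5,8‑dihydronaphthalen‑2‑yl)trideca‑3,11‑dien‑7‑yl acetate | CC(=O)O[C@H](CC/C(C)=C/CCc1ccc2c(c1)C(=O)C(C)=CC2=O)[C@@](C)(O)CCC=C(C)C | target

Total step count: 8
Longest linear sequence: 6 steps (steps 3 to 8, from geraniol)

Steps most likely to fail

1. Step 2. The magnesium alkoxide may lactonise to the butenolide before the iodine–lithium exchange, after which proton transfer from the acidic γ‑position of the lactone (or from the allylic methyl group) can quench the aryllithium; aromatisation may also be incomplete before methylation. Fallback, setting out from 2 and 3 and coming back at 8: the two bonds are made in separate, isolated stages with the alkoxide masked. Addition of 4 to 3 is run with warming to room temperature so that 5 lactonises fully to 5‑(5‑bromo‑2‑iodophenyl)‑4‑methylfuran‑2(5H)‑one F1. The lactone is opened with MeNH(OMe)·HCl/AlMe3 and the freed hydroxyl is silylated (TBSOTf, 2,6‑lutidine) to give (2Z)‑4‑(5‑bromo‑2‑iodophenyl)‑4‑[(tert‑butyldimethylsilyl)oxy]‑N‑methoxy‑N,3‑dimethylbut‑2‑enamide F2. Iodine–magnesium exchange with i‑PrMgCl·LiCl (THF, −40 → 0 °C) and attack of the arylmagnesium on the Weinreb amide then gives 6‑bromo‑4‑[(tert‑butyldimethylsilyl)oxy]‑3‑methylnaphthalen‑1(4H)‑one F3. Bu4NF removes the silyl group and aromatises the ring to 7, which K2CO3/Me2SO4 in acetone converts into 8.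

2. Step 4. Under aprotic conditions the Payne equilibrium of the lithium alkoxide may be set up too slowly or lie too far on the side of the trisubstituted epoxide, so that the propargyllithium decays, reacts through its allenyl terminus or deprotonates the epoxide before the terminal epoxide is intercepted. Fallback, setting out from 10 and coming back at 13: the rearrangement is run under protic conditions with hydroxide as the trap, and the terminal epoxide is then rebuilt and isolated before the carbon nucleophile is added. NaOH (0.5 M in H2O, t‑BuOH, 75 °C) converts 10 by Payne rearrangement and hydroxide opening at C1 into (2R,3S)‑3,7‑dimethyloct‑6‑ene‑1,2,3‑triol F4. TsCl, Et3N and Bu2SnO (2 mol %) in CH2Cl2 sulfonylate only the primary hydroxyl to give (2R,3S)‑2,3‑dihydroxy‑3,7‑dimethyloct‑6‑en‑1‑yl 4‑methylbenzenesulfonate F5. K2CO3 in MeOH closes F5 to the terminal epoxy alcohol 11, which is isolated in this variant; lithiated 1‑(trimethylsilyl)propyne (THF/DMPU, −78 → 0 °C) opens it at CH2 to 12, and K2CO3/MeOH removes the silyl group to give 13.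

3. Step 6. Hydroboration may not discriminate cleanly between terminal 1,2‑addition and addition across the conjugated diene, and the borinate‑bound diol may slow transmetalation so that protodeboronation competes. Fallback, setting out from 13 and 8 and coming back at 17: the roles of the partners are exchanged so that no diene is hydroborated. Alkenylalane 14, made from 13 as in step 5, is quenched with I2 to give (1E,5R,6S)‑1‑iodo‑2,6,10‑trimethylundeca‑1,9‑diene‑5,6‑diol F6. Bromide 8 is vinylated with potassium vinyltrifluoroborate (Pd(dppf)Cl2, Cs2CO3, THF/H2O) to 7‑ethenyl‑1,4‑dimethoxy‑2‑methylnaphthalene F7. 9‑BBN converts F7 into 9‑[2‑(5,8‑dimethoxy‑7‑methylnaphthalen‑2‑yl)ethyl]‑9‑borabicyclo[3.3.1]nonane F8, which is coupled with F6 (Pd(dppf)Cl2, AsPh3, Cs2CO3, DMF/H2O, rt) to give 17.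

Further compounds
F1 | step 2 | 5‑(5‑bromo‑2‑iodophenyl)‑4‑methylfuran‑2(5H)‑one | CC1=CC(=O)OC1c1cc(Br)ccc1I
F2 | step 2 | (2Z)‑4‑(5‑bromo‑2‑iodophenyl)‑4‑[(tert‑butyldimethylsilyl)oxy]‑N‑methoxy‑N,3‑dimethylbut‑2‑enamide | CON(C)C(=O)/C=C(/C)C(O[Si](C)(C)C(C)(C)C)c1cc(Br)ccc1I
F3 | step 2 | 6‑bromo‑4‑[(tert‑butyldimethylsilyl)oxy]‑3‑methylnaphthalen‑1(4H)‑one | O=C1C=C(C)C(O[Si](C)(C)C(C)(C)C)c2cc(Br)ccc12
F4 | step 4 | (2R,3S)‑3,7‑dimethyloct‑6‑ene‑1,2,3‑triol | O[C@H](CO)[C@@](C)(O)CCC=C(C)C
F5 | step 4 | (2R,3S)‑2,3‑dihydroxy‑3,7‑dimethyloct‑6‑en‑1‑yl 4‑methylbenzenesulfonate | O[C@H](COS(=O)(=O)c1ccc(C)cc1)[C@@](C)(O)CCC=C(C)C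
F6 | step 6 | (1E,5R,6S)‑1‑iodo‑2,6,10‑trimethylundeca‑1,9‑diene‑5,6‑diol | O[C@H](CC/C(C)=C/I)[C@@](C)(O)CCC=C(C)C
F7 | step 6 | 7‑ethenyl‑1,4‑dimethoxy‑2‑methylnaphthalene | C=Cc1ccc2c(OC)cc(C)c(OC)c2c1
F8 | step 6 | 9‑[2‑(5,8‑dimethoxy‑7‑methylnaphthalen‑2‑yl)ethyl]‑9‑borabicyclo[3.3.1]nonane | COc1cc(C)c(OC)c2cc(CCB3C4CCCC3CCC4)ccc12
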